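The seven-membered ring is annulated onto a preformed cyclopentane in one pot, with acrolein as a two-carbon linchpin. The step exploits two features of the target: the aldol relationship between the ester carbinol C-6 of the seven-membered ring and C-4 of the five-membered ring (a ketone until the isopropyl group is added), and the trisubstituted ring alkene C-7=C-8. A regiodefined enolate at C-5 adds to the acrolein carbonyl (C-5–C-6, two stereocentres); the resulting vinyl group is then metathesised with the isopropenyl end of the C-1 side chain (C-7=C-8). The precursor is a silyl enol ether whose quaternary C-1 comes from an asymmetric conjugate addition; C-9 is hydroxylated last.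

Key step: step 3

Remark: atoms carry daucane numbers (C-1 methyl-bearing ring-fusion carbon, C-2/C-3 ring CH2, C-4 isopropyl carbinol, C-5 ring-fusion CH, C-6 ester carbinol, C-7=C-8 alkene with methyl on C-8, C-9 free carbinol, C-10 CH2); the sense of induction of the chiral ligand in step 2 is assumed as drawn, and the antipodal ligand would be used otherwise.

Step 1
Reactants: 1 3-ethoxycyclopent-2-en-1-one; 2 4-bromo-2-methylbut-1-ene
Product: 5 3-(3-methylbut-3-en-1-yl)cyclopent-2-en-1-one, via Grignard reagent 3 (not isolated), via tertiary carbinol 4 (not isolated)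
Conditions: Mg, THF, 40 °C; 1, THF, 0 °C; then 1 M HCl, 0 °C to rt
Reagents that add atoms: water O
Why: Stork–Danheiser sequence: 1,2-addition of the homoallylic Grignard reagent to the vinylogous ester, then acid-induced hydrolysis and dehydration, should transpose the carbonyl and give the 3-substituted enone; no stereocentre is formed.

Step 2
Reactants: 5 3-(3-methylbut-3-en-1-yl)cyclopent-2-en-1-one
Product: 7 trimethyl{[(3S)-3-methyl-3-(3-methylbut-3-en-1-yl)cyclopent-1-en-1-yl]oxy}silane, via aluminium enolate 6 (not isolated)
Conditions: Me3Al, Cu(O2CC4H3S) (2 mol %), chiral phosphoramidite ligand (4 mol %), Et2O, −30 °C; then Me3SiOTf, THF, −30 to 0 °C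
Reagents that add atoms: trimethylaluminium C[Al](C)C; trimethylsilyl trifluoromethanesulfonate C[Si](C)(C)OS(=O)(=O)C(F)(F)F
Why: copper-catalysed asymmetric conjugate addition of Me3Al to the β-substituted cyclopentenone should create the quaternary C-1 under ligand control (methyl delivered to one enone face), and O-silylation of the aluminium enolate fixes the enol double bond towards C-5.

Step 3
Reactants: 7 trimethyl{[(3S)-3-methyl-3-(3-methylbut-3-en-1-yl)cyclopent-1-en-1-yl]oxy}silane; 8 acrolein
Product: 12 (3aS,8S,8aS)-8-hydroxy-3a,6-dimethyl-3,3a,4,5,8,8a-hexahydroazulen-1(2H)-one, via lithium enolate 9 (not isolated), via zinc enolate 10 (not isolated), via aldol 11 (not isolated)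
Conditions: MeLi, THF, 0 °C; ZnCl2, then acrolein, −78 °C; AcOH; Ar purge; then toluene, second-generation Hoveyda–Grubbs catalyst (5 mol %), 1,4-benzoquinone (10 mol %), 70 °C
Reagents that add atoms: none
Why: MeLi cleaves the silyl enol ether to the regiodefined lithium enolate, which after transmetalation to zinc adds 1,2 to acrolein through a closed Zimmerman–Traxler transition state to form C-5–C-6; after protonation the ruthenium carbene joins the new vinyl group to the isopropenyl end of the C-1 chain, forming C-7=C-8 with loss of ethylene, so that acrolein acts as a two-carbon linchpin in a formal (5+2) annulation. The closest known reaction types are the zinc-enolate aldol addition of conjugate-addition-derived enolates and ring-closing metathesis to trisubstituted cycloheptenes. The seven-membered ring is closed by ring-closing metathesis, and the ring enforces the Z alkene. C-5 is set by approach of the aldehyde anti to the larger C-1 substituent (the alkenyl chain), which places C-6 cis to the angular methyl and so gives the trans ring fusion; C-6 is set by the chair transition state of the ring-locked (E)-enolate (anti aldol). The step needs enolate regiocontrol (secured by the silyl enol ether), 1,2- over 1,4-addition (favoured at −78 °C with zinc) and suppression of allylic-alcohol isomerisation (benzoquinone); discrimination of methyl from the chain at C-1 is the least secure element, and minor diastereomers would be removed at this stage.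

Step 4
Reactants: 12 (3aS,8S,8aS)-8-hydroxy-3a,6-dimethyl-3,3a,4,5,8,8a-hexahydroazulen-1(2H)-one
Product: 13 (1R,3aS,8S,8aS)-3a,6-dimethyl-1-(propan-2-yl)-1,2,3,3a,4,5,8,8a-octahydroazulene-1,8-diol
Conditions: iPrMgCl (3 equiv), LaCl3·2LiCl (1 equiv), THF, −40 to 0 °C; aq. NH4Cl
Reagents that add atoms: isopropylmagnesium chloride CC(C)[Mg]Cl
Why: lanthanum-promoted Grignard 1,2-addition should outrun enolisation and β-hydride reduction of the hindered ketone, and attack on the face anti to C-6 and the angular methyl (cis to H-5) sets C-4 with the hydroxyl cis to C-6.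

Step 5
Reactants: 13 (1R,3aS,8S,8aS)-3a,6-dimethyl-1-(propan-2-yl)-1,2,3,3a,4,5,8,8a-octahydroazulene-1,8-diol; 14 4-acetoxy-3-methoxybenzoic acid
Product: 15 6-O-(4-acetoxy-3-methoxybenzoyl) ester of diol 13
Conditions: EDC·HCl, DMAP, CH2Cl2, 0 °C to rt
Reagents that add atoms: none
Why: Steglich esterification should acylate the secondary allylic C-6 hydroxyl with retention while the tertiary C-4 hydroxyl stays free.

Step 6
Reactants: 15 6-O-(4-acetoxy-3-methoxybenzoyl) ester of diol 13
Product: 16 (9R)-9-hydroxy derivative of 15 (C-9 hydroxyl trans to the C-6 ester)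
Conditions: SeO2 (0.5 equiv), t-BuOOH (3 equiv), CH2Cl2, rt
Reagents that add atoms: tert-butyl hydroperoxide CC(C)(C)OO (its oxygen is relayed by selenium dioxide O=[Se]=O)
Why: Riley allylic hydroxylation (ene reaction at C-7, then [2,3]-sigmatropic shift) should oxidise the ring CH2 on the more substituted alkene end (C-9) and keep C-7=C-8; approach of selenium anti to the C-6 ester should place the new hydroxyl trans to it.

Step 7
Reactants: 16 (9R)-9-hydroxy derivative of 15
Product: 17 target CNP0189996.3, 6-O-(4-hydroxy-3-methoxybenzoyl) ester of (1R,4R,5S,6S,9R)-dauc-7-ene-4,6,9-triol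
Conditions: K2CO3 (0.2 equiv), MeOH, 0 °C
Reagents that add atoms: none
Why: base-catalysed transesterification should remove the phenolic acetate much faster than it cleaves the hindered secondary vanillate.

Compound list
1 | 3-ethoxycyclopent-2-en-1-one | CCOC1=CC(=O)CC1 | starting material
2 | 4-bromo-2-methylbut-1-ene | CC(=C)CCBr | starting material
3 | (3-methylbut-3-en-1-yl)magnesium bromide | CC(=C)CC[Mg]Br | intermediate
4 | 3-ethoxy-1-(3-methylbut-3-en-1-yl)cyclopent-2-en-1-ol (racemic, formed as its magnesium alkoxide) | CCOC1=CC(O)(CCC(C)=C)CC1 | intermediate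
5 | 3-(3-methylbut-3-en-1-yl)cyclopent-2-en-1-one | CC(=C)CCC1=CC(=O)CC1 | intermediate
6 | dimethylaluminium (3S)-3-methyl-3-(3-methylbut-3-en-1-yl)cyclopent-1-en-1-olate | CC(=C)CC[C@@]1(C)CCC(O[Al](C)C)=C1 | intermediate
7 | trimethyl{[(3S)-3-methyl-3-(3-methylbut-3-en-1-yl)cyclopent-1-en-1-yl]oxy}silane | CC(=C)CC[C@@]1(C)CCC(O[Si](C)(C)C)=C1 | intermediate
8 | acrolein (prop-2-enal) | C=CC=O | starting material
9 | lithium (3S)-3-methyl-3-(3-methylbut-3-en-1-yl)cyclopent-1-en-1-olate | CC(=C)CC[C@@]1(C)CCC(O[Li])=C1 | intermediate
10 | chlorozinc (3S)-3-methyl-3-(3-methylbut-3-en-1-yl)cyclopent-1-en-1-olate | CC(=C)CC[C@@]1(C)CCC(O[Zn]Cl)=C1 | intermediate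
11 | (2S,3S)-2-[(1S)-1-hydroxyprop-2-en-1-yl]-3-methyl-3-(3-methylbut-3-en-1-yl)cyclopentan-1-one | O=C1CC[C@](C)(CCC(C)=C)[C@H]1[C@@H](O)C=C | intermediate
12 | (3aS,8S,8aS)-8-hydroxy-3a,6-dimethyl-3,3a,4,5,8,8a-hexahydroazulen-1(2H)-one | O[C@H]1C=C(C)CC[C@@]2(C)CCC(=O)[C@H]12 | intermediate
13 | (1R,3aS,8S,8aS)-3a,6-dimethyl-1-(propan-2-yl)-1,2,3,3a,4,5,8,8a-octahydroazulene-1,8-diol | O[C@H]1C=C(C)CC[C@@]2(C)CC[C@@](O)(C(C)C)[C@H]12 | intermediate
14 | 4-acetoxy-3-methoxybenzoic acid | COc1cc(C(=O)O)ccc1OC(C)=O | starting material
15 | 6-O-(4-acetoxy-3-methoxybenzoyl) ester of diol 13 | COc1cc(C(=O)O[C@H]2C=C(C)CC[C@@]3(C)CC[C@@](O)(C(C)C)[C@H]23)ccc1OC(C)=O | intermediate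
16 | (9R)-9-hydroxy derivative of 15 | COc1cc(C(=O)O[C@H]2C=C(C)[C@H](O)C[C@@]3(C)CC[C@@](O)(C(C)C)[C@H]23)ccc1OC(C)=O | intermediate
17 | target CNP0189996.3 | COc1cc(C(=O)O[C@H]2C=C(C)[C@H](O)C[C@@]3(C)CC[C@@](O)(C(C)C)[C@H]23)ccc1O | target

Total step count: 7. Longest linear sequence: 7 steps (from 1).

Steps most likely to fail

Step 3. The aldol may lose diastereoselectivity (methyl versus chain discrimination at C-1, anti versus syn), and the hot metathesis in the presence of zinc salts may cause retro-aldol cleavage or isomerisation of the allylic alcohol. The fallback sets out from 7 and separates the two bond formations with a protected intermediate. A Mukaiyama aldol addition of 7 to acrolein (BF3·OEt2, CH2Cl2, −78 °C) would give aldol 11, which is isolated and freed from minor diastereomers. Silylation (Et3SiOTf, 2,6-lutidine) would give the triethylsilyl ether of aldol 11 F1. Ring-closing metathesis (second-generation Hoveyda–Grubbs catalyst, toluene, 70 °C) would give the triethylsilyl ether of the bicyclic ketone F2. Desilylation (pyridinium p-toluenesulfonate, MeOH) comes back to the route at 12.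

Step 6. The ene reaction may be sluggish at the alkene deactivated by the allylic ester, with erosion of facial control or over-oxidation to the enone. The fallback sets out from 15 and replaces direct stereoselective hydroxylation by oxidation and reduction. Stoichiometric SeO2 in dioxane at 80 °C, followed by Dess–Martin periodinane on the crude mixture, would converge all C-9 oxidised material to the C-9 enone F4. Luche reduction (NaBH4, CeCl3, MeOH, −78 °C), with hydride delivered anti to the angular methyl, comes back to the route at 16.

Step 4. The basic reagent may enolise the hindered ketone (epimerisation at C-5), cleave the magnesium aldolate by retro-aldol reaction, or reduce the ketone by β-hydride transfer. The fallback sets out from 12 and uses an sp2 nucleophile without β-hydrogens on magnesium-bound carbon. Prop-1-en-2-ylmagnesium bromide with CeCl3 (THF, −78 °C) would give the isopropenyl carbinol F3. Chemoselective hydrogenation of its 1,1-disubstituted alkene (H2, RhCl(PPh3)3, benzene, rt) leaves the trisubstituted ring alkene and comes back to the route at 13.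

Further compounds
F1 | step 3 | triethylsilyl ether of aldol 11 | O=C1CC[C@](C)(CCC(C)=C)[C@H]1[C@@H](O[Si](CC)(CC)CC)C=C
F2 | step 3 | triethylsilyl ether of bicyclic ketone 12 | CC[Si](CC)(CC)O[C@H]1C=C(C)CC[C@@]2(C)CCC(=O)[C@H]12
F3 | step 4 | isopropenyl carbinol (prop-1-en-2-yl analogue of diol 13 at C-4, same configuration) | O[C@H]1C=C(C)CC[C@@]2(C)CC[C@@](O)(C(C)=C)[C@H]12
F4 | step 6 | C-9 enone (9-oxo analogue of 16) | COc1cc(C(=O)O[C@H]2C=C(C)C(=O)C[C@@]3(C)CC[C@@](O)(C(C)C)[C@H]23)ccc1OC(C)=O
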